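**Plan**

- The target is a linear trimer with two CH2 bridges: ring A (enolised 2-butanoyl-4,4-dimethylcyclohexanetrione), ring B (butanoylphloroglucinol) and ring C (butanoylphloroglucinol 4-methyl ether).
- Retrosynthesis cuts first the bond between the ring A methylene carbon and ring B, then the CH2–ring B bond of the B–C diarylmethane (CH2 stays on ring C). It then cuts the two C–CH3 bonds of ring A, the O–CH3 bond of ring C and the aryl–acyl bond, so that all three rings come from butanoylphloroglucinol.
- Enabling feature: C6 of ring A and its exocyclic CH2 lie between the C1 and C5 carbonyls of a vinylogous acid, so a 6-(dimethylaminomethyl) betaine can shed dimethylamine to a cross-conjugated 6-methylidene ene-trione. The free C–H of ring B lies between two hydroxylated carbons, next to the hydroxyl para to the acyl group, and is the most nucleophilic carbon of the partner.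
- Forward order: acylation of phloroglucinol; ring C branch by 4-O-methylation, aminomethylation and union with ring B through an ortho-quinone methide; ring A branch by dearomative gem-dimethylation and aminomethylation; the last step joins ring A–CH2 to ring B–CH2–ring C. The dimethylamino helper leaves in each coupling and no protecting group is used.
- Stereochemistry: none to set (no stereocentre, no stereogenic double bond; the enol forms are tautomers).

Key step: step 7

Remark on the chemistry: ring A is written as the enol tautomer of the given SMILES and its keto–enol tautomers are treated as one compound. The aminomethyl compounds are drawn in neutral form although they should exist as zwitterions.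

**Route**

Step 1
Reactants: 1 phloroglucinol + 2 butanoyl chloride
Product: 3 1-(2,4,6-trihydroxyphenyl)butan-1-one (butanoylphloroglucinol)
Conditions: AlCl3 (3.5 equiv), PhNO2/CH2Cl2, 0 °C → 45 °C; then ice/1 M HCl
Reagents that add atoms: none
Why: Friedel–Crafts C-acylation of the symmetrical, strongly activated triol, where the chelated aryl ketone–AlCl3 complex deactivates the ring so that mono-acylation should dominate.

Step 2
Reactants: 3 butanoylphloroglucinol
Product: 4 1-(2,6-dihydroxy-4-methoxyphenyl)butan-1-one
Conditions: Me2SO4 (1.0 equiv), K2CO3 (1.0 equiv), acetone, rt → 40 °C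
Reagents that add atoms: dimethyl sulfate, COS(=O)(=O)OC
Why: Williamson ether synthesis in which the 4-OH para to the ketone, the most acidic phenol and the only one not tied to the carbonyl by a hydrogen-bond chelate, should take the single equivalent of methylating agent.

Step 3
Reactants: 4 1-(2,6-dihydroxy-4-methoxyphenyl)butan-1-one
Product: 5 1-[3-[(dimethylamino)methyl]-2,6-dihydroxy-4-methoxyphenyl]butan-1-one
Conditions: 37% aq. CH2O (1.0 equiv), 40% aq. Me2NH (1.0 equiv), EtOH, 0 °C → rt
Reagents that add atoms: formaldehyde, C=O; dimethylamine, CNC
Why: Mannich reaction at one of the two equivalent free ring carbons ortho to a phenol, with one equivalent of iminium and crystallisation of the zwitterionic product expected to hold the reaction at mono-aminomethylation.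

Step 4
Reactants: 5 ring C Mannich base + 3 butanoylphloroglucinol
Product: 7 1-[3-[(3-butanoyl-2,4-dihydroxy-6-methoxyphenyl)methyl]-2,4,6-trihydroxyphenyl]butan-1-one (ring B–ring C diarylmethane), via ortho-quinone methide 6 (not isolated)
Conditions: 3 (3 equiv), slow addition of 5, 1,4-dioxane, 95 °C, N2 sweep
Reagents that add atoms: none
Why: Thermal loss of dimethylamine from the phenolic Mannich base should give ortho-quinone methide 6, which a free ring carbon of 3 captures in a Michael-type Friedel–Crafts alkylation followed by re-aromatisation, the excess of 3 suppressing a second capture.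

Step 5
Reactants: 3 butanoylphloroglucinol
Product: 8 2-butanoyl-3,5-dihydroxy-4,4-dimethylcyclohexa-2,5-dien-1-one (butanoylfilicinic acid)
Conditions: NaOMe (3.2 equiv), MeI (2.3 equiv), MeOH, 0 °C → rt; then 1 M HCl
Reagents that add atoms: iodomethane, CI
Why: Dearomative C-methylation of the phloroglucinol polyanion, in which the first methyl group makes its carbon the most electron-rich site so that the second should enter at the same carbon, and the resulting vinylogous-acid anion is a poor nucleophile for a third alkylation.

Step 6
Reactants: 8 butanoylfilicinic acid
Product: 9 2-butanoyl-6-[(dimethylamino)methyl]-3,5-dihydroxy-4,4-dimethylcyclohexa-2,5-dien-1-one (betaine)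
Conditions: 37% aq. CH2O (1.5 equiv) and 40% aq. Me2NH (1.5 equiv) premixed, EtOH, 0 °C, slow addition of 8; cold filtration
Reagents that add atoms: formaldehyde, C=O; dimethylamine, CNC
Why: Mannich reaction at C6, the only nucleophilic ring carbon of the enolised triketone, with inverse addition into excess iminium at 0 °C keeping free 8 low so that the ammonium enolate betaine should precipitate before it can lose the amine.

Step 7
Reactants: 9 ring A betaine + 7 ring B–ring C diarylmethane
Product: 11 2-butanoyl-6-[[3-butanoyl-5-[(3-butanoyl-2,4-dihydroxy-6-methoxyphenyl)methyl]-2,4,6-trihydroxyphenyl]methyl]-3,5-dihydroxy-4,4-dimethylcyclohexa-2,5-dien-1-one (the target), via ene-trione 10 (not isolated)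
Conditions: 7 (1.0 equiv), 9 (1.05 equiv, in portions), MeCN, 55 °C, N2; then 0.5 M HCl wash
Reagents that add atoms: none
Why: On gentle warming the betaine 9, the ammonium enolate of a vinylogous acid, should lose dimethylamine by an E1cB path to give the cross-conjugated 6-methylidene ene-trione 10, whose exocyclic CH2 is attacked by the free ring B carbon of 7, and tautomerisation then restores aromatic ring B and the enolised triketone ring A. The closest known reaction type is the retro-Mannich/Michael-type Friedel–Crafts alkylation of acylphloroglucinols by 2-methylidene-1,3-dicarbonyl compounds and ortho-quinone methides released from Mannich bases. No ring is closed and no stereocentre is formed, so neither a mode of closure nor a controlling element is at issue. The step needs C- over O-alkylation, which the reversibility of phenoxide O-addition to 10 and the stability of the aromatic C-alkylated product should secure. It also needs ring B over ring C selectivity, which the substrate secures because ring B keeps a free hydroxyl para to its butanoyl group (the most acidic phenol, whose phenoxide activates the adjacent free carbon) whereas in ring C that oxygen is methylated and the free carbon is flanked by the methoxy group. One equivalent of 9 and a temperature near 55 °C should limit a second capture and methylene exchange between the two bridges, the liberated dimethylamine being buffered as the salt of the acidic triketone enol.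

**Compound list**

1 | phloroglucinol (benzene-1,3,5-triol) | Oc1cc(O)cc(O)c1 | starting material
2 | butanoyl chloride | CCCC(=O)Cl | starting material
3 | 1-(2,4,6-trihydroxyphenyl)butan-1-one (butanoylphloroglucinol) | CCCC(=O)c1c(O)cc(O)cc1O | intermediate
4 | 1-(2,6-dihydroxy-4-methoxyphenyl)butan-1-one | CCCC(=O)c1c(O)cc(OC)cc1O | intermediate
5 | 1-[3-[(dimethylamino)methyl]-2,6-dihydroxy-4-methoxyphenyl]butan-1-one | CCCC(=O)c1c(O)cc(OC)c(CN(C)C)c1O | intermediate
6 | 2-butanoyl-3-hydroxy-5-methoxy-6-methylidenecyclohexa-2,4-dien-1-one (ring C ortho-quinone methide) | CCCC(=O)C1=C(O)C=C(OC)C(=C)C1=O | intermediate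
7 | 1-[3-[(3-butanoyl-2,4-dihydroxy-6-methoxyphenyl)methyl]-2,4,6-trihydroxyphenyl]butan-1-one | CCCC(=O)c1c(O)cc(O)c(Cc2c(OC)cc(O)c(C(=O)CCC)c2O)c1O | intermediate
8 | 2-butanoyl-3,5-dihydroxy-4,4-dimethylcyclohexa-2,5-dien-1-one (butanoylfilicinic acid) | CCCC(=O)C1=C(O)C(C)(C)C(O)=CC1=O | intermediate
9 | 2-butanoyl-6-[(dimethylamino)methyl]-3,5-dihydroxy-4,4-dimethylcyclohexa-2,5-dien-1-one | CCCC(=O)C1=C(O)C(C)(C)C(O)=C(CN(C)C)C1=O | intermediate
10 | 2-butanoyl-3-hydroxy-4,4-dimethyl-6-methylidenecyclohex-2-ene-1,5-dione (ring A ene-trione) | CCCC(=O)C1=C(O)C(C)(C)C(=O)C(=C)C1=O | intermediate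
11 | 2-butanoyl-6-[[3-butanoyl-5-[(3-butanoyl-2,4-dihydroxy-6-methoxyphenyl)methyl]-2,4,6-trihydroxyphenyl]methyl]-3,5-dihydroxy-4,4-dimethylcyclohexa-2,5-dien-1-one | CCCC(=O)C1=C(O)C(C)(C)C(O)=C(Cc2c(O)c(Cc3c(OC)cc(O)c(C(=O)CCC)c3O)c(O)c(C(=O)CCC)c2O)C1=O | target

**Step count and risks**

Total step count: 7. Longest linear sequence: 5 steps (steps 1, 2, 3, 4 and 7); the ring A branch (steps 1, 5, 6) joins at step 7.

Steps most likely to fail:

1. Step 7. The ene-trione may be captured at the free carbon of ring C or a second time, and the liberated amine may trigger methylene exchange between the two bridges. The fallback reverses the order of union. It sets out from 9 and 3 and comes back to the route at 11. Betaine 9 would be warmed with an excess of 3 (MeCN, 55 °C) so that ene-trione 10 is captured by 3, which should give the ring A–ring B dimer 2-butanoyl-6-[(3-butanoyl-2,4,6-trihydroxyphenyl)methyl]-3,5-dihydroxy-4,4-dimethylcyclohexa-2,5-dien-1-one F1. Its only free aromatic C–H is on ring B. F1 would then be heated with Mannich base 5 (1,4-dioxane, 90 °C) so that ortho-quinone methide 6 is captured at that carbon, which should give 11 with no choice of site left open.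

2. Step 6. The betaine may lose dimethylamine while free 8 is still present, so that the ene-trione is consumed by homo-coupling and 9 cannot be isolated. The fallback makes the homo-coupled compound on purpose and uses it as the ene-trione source. It sets out from 8 and comes back to the route at 11. Condensation of 8 with 37% aq. CH2O (0.5 equiv, EtOH/H2O, rt; Knoevenagel condensation then Michael addition) should give 6,6'-methylenebis(2-butanoyl-3,5-dihydroxy-4,4-dimethylcyclohexa-2,5-dien-1-one) F2. Warming F2 with 7 and Et3N in MeCN (50–60 °C) should bring about the retro-Michael/Michael methylene exchange known for methylene-bridged acylphloroglucinols in base. The bridge between two dearomatised rings should open faster than a bridge to an aromatic ring, releasing 10 for capture by ring B of 7 to give 11, with 8 recycled.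

3. Step 4. Amine expulsion from the aromatic Mannich base may be sluggish, and forcing it may lead to capture of the ortho-quinone methide at both free carbons of 3 or to self-condensation. The fallback avoids a ring C electrophile by desymmetrisation. It sets out from 3 and comes back to the route at 7. Condensation of 3 (in excess) with 37% aq. CH2O (0.5 equiv, dilute aq. NaOH, 0 °C; hydroxymethylation followed by Friedel–Crafts alkylation) should give the symmetrical dimer bis(3-butanoyl-2,4,6-trihydroxyphenyl)methane F3. One equivalent of Me2SO4 with K2CO3 in acetone should then methylate one of the two equivalent hydroxyls para to a butanoyl group to give 7, with unreacted F3 recycled.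

**Further compounds**

F1 | step 7 | 2-butanoyl-6-[(3-butanoyl-2,4,6-trihydroxyphenyl)methyl]-3,5-dihydroxy-4,4-dimethylcyclohexa-2,5-dien-1-one | CCCC(=O)C1=C(O)C(C)(C)C(O)=C(Cc2c(O)cc(O)c(C(=O)CCC)c2O)C1=O
F2 | step 6 | 6,6'-methylenebis(2-butanoyl-3,5-dihydroxy-4,4-dimethylcyclohexa-2,5-dien-1-one) | CCCC(=O)C1=C(O)C(C)(C)C(O)=C(CC2=C(O)C(C)(C)C(O)=C(C(=O)CCC)C2=O)C1=O
F3 | step 4 | bis(3-butanoyl-2,4,6-trihydroxyphenyl)methane | CCCC(=O)c1c(O)cc(O)c(Cc2c(O)cc(O)c(C(=O)CCC)c2O)c1O
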